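**Retrosynthetic overview**
- The dehydrohydantoin is attached last, by condensing the free 2-amino group of the fully substituted 2-amino-1-methylimidazole with silyl-activated 1-methylparabanic acid (itself closed beforehand from N-methylurea and oxalyl chloride).
- The 2-aminoimidazole ring comes from an α-(methylamino) benzyl ketone and cyanamide; the N-methyl nitrogen becomes N1 and the ketone carbon becomes C4.
- The ketone comes from a β-keto tert-butyl ester by acidolysis and decarboxylation; its key C–C bond is made by a crossed Claisen condensation of the lithium enolate of tert-butyl (4-methoxyphenyl)acetate with the acyl imidazole of an N-Boc-N-methyl arylalanine.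
- The arylalanine comes from O-benzyl-protected 3-hydroxy-4,5-dimethoxybenzaldehyde by Horner–Wadsworth–Emmons olefination with a phosphonoglycinate, hydrogenation and N-methylation.
- Ring order: parabanic ring (side branch), then the imidazole ring, then the two are joined; the phenol stays a benzyl ether until just before the last step.

Assumption: the target has no stereocentre and no stereogenic double bond, so it is made as the single achiral compound drawn; the one stereocentre carried by the intermediates is used racemic because it is erased when the imidazole aromatises.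

**Step 1**
Reactants: 1 3-hydroxy-4,5-dimethoxybenzaldehyde
Product: 2 3-(benzyloxy)-4,5-dimethoxybenzaldehyde
Conditions: BnBr (1.1 equiv), K2CO3 (1.5 equiv), DMF, 50 °C, 4 h
Reagents that add atoms: benzyl bromide, BrCc1ccccc1
Why: Williamson ether synthesis on the only acidic OH masks the phenol against the later NaH/MeI and enolate steps.

**Step 2**
Reactants: 2 3-(benzyloxy)-4,5-dimethoxybenzaldehyde; 3 methyl 2-[(tert-butoxycarbonyl)amino]-2-(dimethoxyphosphoryl)acetate
Product: 4 methyl (Z)-3-[3-(benzyloxy)-4,5-dimethoxyphenyl]-2-[(tert-butoxycarbonyl)amino]prop-2-enoate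
Conditions: DBU (1.2 equiv), CH2Cl2, 0 °C to rt, 12 h
Reagents that add atoms: none
Why: Horner–Wadsworth–Emmons olefination of a non-enolisable aryl aldehyde with the stabilised phosphonoglycinate anion gives the Z-dehydroamino ester reliably, and the alkene geometry is removed in the next step.

**Step 3**
Reactants: 4 methyl (Z)-3-[3-(benzyloxy)-4,5-dimethoxyphenyl]-2-[(tert-butoxycarbonyl)amino]prop-2-enoate
Product: 5 methyl 3-[3-(benzyloxy)-4,5-dimethoxyphenyl]-2-[(tert-butoxycarbonyl)amino]propanoate (racemic)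
Conditions: H2 (4 bar), [Rh(C8H12)2]BF4 (bis(1,5-cyclooctadiene)rhodium tetrafluoroborate, 1 mol %), 1,4-bis(diphenylphosphino)butane (1.1 mol %), degassed MeOH, rt, 16 h
Reagents that add atoms: none
Why: Homogeneous rhodium–diphosphine hydrogenation of the chelating enamide reduces only the C=C bond and leaves the benzyl ether intact; the achiral ligand gives the new stereocentre as a racemate, which is sufficient.

**Step 4**
Reactants: 5 methyl 3-[3-(benzyloxy)-4,5-dimethoxyphenyl]-2-[(tert-butoxycarbonyl)amino]propanoate (racemic)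
Product: 6 methyl 3-[3-(benzyloxy)-4,5-dimethoxyphenyl]-2-[(tert-butoxycarbonyl)(methyl)amino]propanoate (racemic)
Conditions: NaH (1.3 equiv), MeI (3 equiv), THF/DMF 10:1, 0 °C to rt, 6 h
Reagents that add atoms: iodomethane, CI
Why: N-alkylation of the carbamate anion (SN2 on MeI) is selective because the carbamate N–H is the most acidic site and the phenol is already protected.

**Step 5**
Reactants: 6 methyl 3-[3-(benzyloxy)-4,5-dimethoxyphenyl]-2-[(tert-butoxycarbonyl)(methyl)amino]propanoate (racemic)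
Product: 7 3-[3-(benzyloxy)-4,5-dimethoxyphenyl]-2-[(tert-butoxycarbonyl)(methyl)amino]propanoic acid (racemic)
Conditions: LiOH·H2O (3 equiv), THF/MeOH/H2O 3:1:1, rt, 12 h; then 1 M HCl to pH 3 at 0 °C
Reagents that add atoms: lithium hydroxide, [Li+].[OH-]
Why: Saponification of the methyl ester leaves the Boc carbamate and both ether types untouched.

**Step 6**
Reactants: 7 3-[3-(benzyloxy)-4,5-dimethoxyphenyl]-2-[(tert-butoxycarbonyl)(methyl)amino]propanoic acid (racemic)
Product: 8 tert-butyl N-{3-[3-(benzyloxy)-4,5-dimethoxyphenyl]-1-(1H-imidazol-1-yl)-1-oxopropan-2-yl}-N-methylcarbamate (racemic acyl imidazole)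
Conditions: 1,1'-carbonyldiimidazole (1.15 equiv), CH2Cl2, rt, 1.5 h; quick ice-water wash, dry, concentrate, use the same day
Reagents that add atoms: 1,1'-carbonyldiimidazole, O=C(n1ccnc1)n1ccnc1
Why: Carboxyl activation as the acyl imidazolide is driven by CO2 loss and gives an acyl donor with no N–H that is far more electrophilic than an ester.

**Step 7**
Reactants: 9 (4-methoxyphenyl)acetic acid
Product: 10 tert-butyl (4-methoxyphenyl)acetate
Conditions: Boc2O (2 equiv), DMAP (0.3 equiv), tBuOH, 35 °C, 12 h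
Reagents that add atoms: di-tert-butyl dicarbonate, CC(C)(C)OC(=O)OC(=O)OC(C)(C)C
Why: DMAP-catalysed esterification through the mixed carbonic anhydride gives the tert-butyl ester, which cannot self-condense easily and is later removed by acid together with the Boc group.

**Step 8**
Reactants: 8 tert-butyl N-{3-[3-(benzyloxy)-4,5-dimethoxyphenyl]-1-(1H-imidazol-1-yl)-1-oxopropan-2-yl}-N-methylcarbamate; 10 tert-butyl (4-methoxyphenyl)acetate
Product: 11 tert-butyl 5-[3-(benzyloxy)-4,5-dimethoxyphenyl]-4-[(tert-butoxycarbonyl)(methyl)amino]-2-(4-methoxyphenyl)-3-oxopentanoate (diastereomer and enol mixture)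
Conditions: 10 (2.3 equiv), LiN(SiMe3)2 (2.3 equiv), THF, −78 °C, 45 min; add 8 (1.0 equiv) in THF, −78 to −20 °C, 2 h; AcOH (2.5 equiv) at −78 °C, then aqueous work-up
Reagents that add atoms: none
Why: Crossed Claisen condensation (C-acylation of the preformed ester enolate by the acyl imidazole) is pulled forward by deprotonation of the β-keto ester by the second equivalent of enolate; the new C2 stereocentre is uncontrolled and is lost on decarboxylation.

**Step 9**
Reactants: 11 tert-butyl 5-[3-(benzyloxy)-4,5-dimethoxyphenyl]-4-[(tert-butoxycarbonyl)(methyl)amino]-2-(4-methoxyphenyl)-3-oxopentanoate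
Product: 13 4-[3-(benzyloxy)-4,5-dimethoxyphenyl]-1-(4-methoxyphenyl)-3-(methylamino)butan-2-one trifluoroacetate (racemic), via β-keto acid salt 12 (not isolated)
Conditions: TFA/CH2Cl2 1:2, 0 °C to rt, 3 h; evaporate; toluene, 50 °C, 30 min; isolated as the trifluoroacetate salt
Reagents that add atoms: trifluoroacetic acid, OC(=O)C(F)(F)F
Why: Acidolysis removes Boc and the tert-butyl ester as isobutylene and the α-aryl β-keto acid then decarboxylates through the cyclic six-membered transition state, while the protonated amine cannot cyclise onto the ester to a tetramic acid.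

**Step 10**
Reactants: 13 4-[3-(benzyloxy)-4,5-dimethoxyphenyl]-1-(4-methoxyphenyl)-3-(methylamino)butan-2-one trifluoroacetate; 14 cyanamide
Product: 16 5-{[3-(benzyloxy)-4,5-dimethoxyphenyl]methyl}-4-[(4-methoxyphenyl)methyl]-1-methyl-1H-imidazol-2-amine, via guanidino ketone 15 (not isolated)
Conditions: H2NCN (5 equiv), EtOH/H2O 1:1, pH 4.5, 95 °C, 3 h; then aq. Na2CO3, extract
Reagents that add atoms: none
Why: In this α-aminoketone–cyanamide cyclocondensation the secondary amine adds to the nitrile to give a guanidine whose NH2 condenses with the ketone and aromatises, so the N-methyl nitrogen must become N1 and the stereocentre is erased.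

**Step 11**
Reactants: 16 5-{[3-(benzyloxy)-4,5-dimethoxyphenyl]methyl}-4-[(4-methoxyphenyl)methyl]-1-methyl-1H-imidazol-2-amine
Product: 17 5-({2-amino-4-[(4-methoxyphenyl)methyl]-1-methyl-1H-imidazol-5-yl}methyl)-2,3-dimethoxyphenol
Conditions: H2 (1 atm), 10% Pd/C, MeOH, rt, 6 h
Reagents that add atoms: none
Why: Palladium-catalysed hydrogenolysis cleaves only the O-benzyl bond, since the aromatic aminoimidazole and the methyl ethers are inert under these conditions.

**Step 12**
Reactants: 18 N-methylurea; 19 oxalyl chloride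
Product: 20 1-methylimidazolidine-2,4,5-trione (1-methylparabanic acid)
Conditions: (COCl)2 (1.05 equiv), dry THF, 0 °C then reflux, 2 h
Reagents that add atoms: none
Why: Double N-acylation of the urea by the bis-acid chloride is a cyclocondensation that closes the five-membered trione with loss of HCl.

**Step 13**
Reactants: 17 5-({2-amino-4-[(4-methoxyphenyl)methyl]-1-methyl-1H-imidazol-5-yl}methyl)-2,3-dimethoxyphenol; 20 1-methylimidazolidine-2,4,5-trione
Product: 24 4-({5-[(3-hydroxy-4,5-dimethoxyphenyl)methyl]-4-[(4-methoxyphenyl)methyl]-1-methyl-1H-imidazol-2-yl}amino)-1-methyl-1H-imidazole-2,5-dione (target CNP0321799.0), via silyl imidate 21 (not isolated), via phenol silyl ether 22 (not isolated), via O-silylated condensation product 23 (not isolated)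
Conditions: 20 (2 equiv), N,O-bis(trimethylsilyl)acetamide (5 equiv), MeCN, 80 °C, 1 h; then 17, toluene, 110 °C, 14 h; aqueous MeOH work-up
Reagents that add atoms: none
Why: Silyl-activated condensation (addition–elimination giving an acyl amidine): the silylating agent turns the imide C4 carbonyl into an O-silyl imidate and caps the phenol, and the exocyclic amine displaces silanolate at C4 before work-up removes the silyl groups.

**Compound list**
1 | 3-hydroxy-4,5-dimethoxybenzaldehyde | O=Cc1cc(O)c(OC)c(OC)c1 | starting material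
2 | 3-(benzyloxy)-4,5-dimethoxybenzaldehyde | O=Cc1cc(OCc2ccccc2)c(OC)c(OC)c1 | intermediate
3 | methyl 2-[(tert-butoxycarbonyl)amino]-2-(dimethoxyphosphoryl)acetate (racemic) | COC(=O)C(NC(=O)OC(C)(C)C)P(=O)(OC)OC | starting material
4 | methyl (Z)-3-[3-(benzyloxy)-4,5-dimethoxyphenyl]-2-[(tert-butoxycarbonyl)amino]prop-2-enoate | COC(=O)/C(NC(=O)OC(C)(C)C)=C/c1cc(OCc2ccccc2)c(OC)c(OC)c1 | intermediate
5 | methyl 3-[3-(benzyloxy)-4,5-dimethoxyphenyl]-2-[(tert-butoxycarbonyl)amino]propanoate (racemic) | COC(=O)C(Cc1cc(OCc2ccccc2)c(OC)c(OC)c1)NC(=O)OC(C)(C)C | intermediate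
6 | methyl 3-[3-(benzyloxy)-4,5-dimethoxyphenyl]-2-[(tert-butoxycarbonyl)(methyl)amino]propanoate (racemic) | COC(=O)C(Cc1cc(OCc2ccccc2)c(OC)c(OC)c1)N(C)C(=O)OC(C)(C)C | intermediate
7 | 3-[3-(benzyloxy)-4,5-dimethoxyphenyl]-2-[(tert-butoxycarbonyl)(methyl)amino]propanoic acid (racemic) | OC(=O)C(Cc1cc(OCc2ccccc2)c(OC)c(OC)c1)N(C)C(=O)OC(C)(C)C | intermediate
8 | tert-butyl N-{3-[3-(benzyloxy)-4,5-dimethoxyphenyl]-1-(1H-imidazol-1-yl)-1-oxopropan-2-yl}-N-methylcarbamate (racemic) | O=C(n1ccnc1)C(Cc1cc(OCc2ccccc2)c(OC)c(OC)c1)N(C)C(=O)OC(C)(C)C | intermediate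
9 | (4-methoxyphenyl)acetic acid | COc1ccc(CC(=O)O)cc1 | starting material
10 | tert-butyl (4-methoxyphenyl)acetate | COc1ccc(CC(=O)OC(C)(C)C)cc1 | intermediate
11 | tert-butyl 5-[3-(benzyloxy)-4,5-dimethoxyphenyl]-4-[(tert-butoxycarbonyl)(methyl)amino]-2-(4-methoxyphenyl)-3-oxopentanoate (diastereomer mixture) | COc1ccc(cc1)C(C(=O)OC(C)(C)C)C(=O)C(Cc1cc(OCc2ccccc2)c(OC)c(OC)c1)N(C)C(=O)OC(C)(C)C | intermediate
12 | 5-[3-(benzyloxy)-4,5-dimethoxyphenyl]-2-(4-methoxyphenyl)-4-(methylamino)-3-oxopentanoic acid trifluoroacetate | COc1ccc(cc1)C(C(=O)O)C(=O)C(Cc1cc(OCc2ccccc2)c(OC)c(OC)c1)NC.OC(=O)C(F)(F)F | intermediate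
13 | 4-[3-(benzyloxy)-4,5-dimethoxyphenyl]-1-(4-methoxyphenyl)-3-(methylamino)butan-2-one trifluoroacetate (racemic) | COc1ccc(CC(=O)C(Cc2cc(OCc3ccccc3)c(OC)c(OC)c2)NC)cc1.OC(=O)C(F)(F)F | intermediate
14 | cyanamide | NC#N | starting material
15 | 1-{1-[3-(benzyloxy)-4,5-dimethoxyphenyl]-4-(4-methoxyphenyl)-3-oxobutan-2-yl}-1-methylguanidine | COc1ccc(CC(=O)C(Cc2cc(OCc3ccccc3)c(OC)c(OC)c2)N(C)C(N)=N)cc1 | intermediate
16 | 5-{[3-(benzyloxy)-4,5-dimethoxyphenyl]methyl}-4-[(4-methoxyphenyl)methyl]-1-methyl-1H-imidazol-2-amine | COc1ccc(Cc2nc(N)n(C)c2Cc2cc(OCc3ccccc3)c(OC)c(OC)c2)cc1 | intermediate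
17 | 5-({2-amino-4-[(4-methoxyphenyl)methyl]-1-methyl-1H-imidazol-5-yl}methyl)-2,3-dimethoxyphenol | COc1ccc(Cc2nc(N)n(C)c2Cc2cc(O)c(OC)c(OC)c2)cc1 | intermediate
18 | N-methylurea | CNC(N)=O | starting material
19 | oxalyl chloride | O=C(Cl)C(=O)Cl | starting material
20 | 1-methylimidazolidine-2,4,5-trione (1-methylparabanic acid) | CN1C(=O)NC(=O)C1=O | intermediate
21 | 1-methyl-4-[(trimethylsilyl)oxy]-1H-imidazole-2,5-dione | CN1C(=O)N=C(O[Si](C)(C)C)C1=O | intermediate
22 | 5-({3,4-dimethoxy-5-[(trimethylsilyl)oxy]phenyl}methyl)-4-[(4-methoxyphenyl)methyl]-1-methyl-1H-imidazol-2-amine | COc1ccc(Cc2nc(N)n(C)c2Cc2cc(O[Si](C)(C)C)c(OC)c(OC)c2)cc1 | intermediate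
23 | O-trimethylsilyl ether of 24 at the phenol | COc1ccc(Cc2nc(NC3=NC(=O)N(C)C3=O)n(C)c2Cc2cc(O[Si](C)(C)C)c(OC)c(OC)c2)cc1 | intermediate
24 | 4-({5-[(3-hydroxy-4,5-dimethoxyphenyl)methyl]-4-[(4-methoxyphenyl)methyl]-1-methyl-1H-imidazol-2-yl}amino)-1-methyl-1H-imidazole-2,5-dione | COc1ccc(Cc2nc(NC3=NC(=O)N(C)C3=O)n(C)c2Cc2cc(O)c(OC)c(OC)c2)cc1 | target

**Totals**
Total step count: 13. Longest linear sequence: 11 steps (steps 1, 2, 3, 4, 5, 6, 8, 9, 10, 11, 13); steps 7 and 12 are side branches.

**Three steps most likely to fail, with fallbacks**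

Step 8. The stabilised, hindered arylacetate enolate may acylate slowly or simply deprotonate 8 at its α-carbon. The fallback sets out from 6 (with 10 as partner) and comes back at 11. Ester 6 is reduced with iBu2AlH (CH2Cl2, −78 °C) to the aldehyde tert-butyl N-{1-[3-(benzyloxy)-4,5-dimethoxyphenyl]-3-oxopropan-2-yl}-N-methylcarbamate F1. The lithium enolate of 10 (LiN(SiMe3)2, THF, −78 °C) is added to this much better electrophile in an aldol addition, giving the β-hydroxy ester tert-butyl 5-[3-(benzyloxy)-4,5-dimethoxyphenyl]-4-[(tert-butoxycarbonyl)(methyl)amino]-3-hydroxy-2-(4-methoxyphenyl)pentanoate F2 as a diastereomer mixture. Oxidation of F2 with Dess–Martin periodinane (CH2Cl2, NaHCO3, rt) gives 11.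

Step 10. The cyclocondensation is pH-sensitive; cyanamide can hydrolyse or oligomerise, and the amine salt can decompose before it is guanylated. The fallback sets out from 13 and comes back at 16. Salt 13 is guanylated with N,N'-di-Boc-N''-triflylguanidine and Et3N (CH2Cl2, rt) to the isolable, chromatographable protected guanidine 1-{1-[3-(benzyloxy)-4,5-dimethoxyphenyl]-4-(4-methoxyphenyl)-3-oxobutan-2-yl}-2,3-bis(tert-butoxycarbonyl)-1-methylguanidine F3. Treatment of F3 with TFA/CH2Cl2 and then warming in EtOH at 60 °C removes both Boc groups and cyclodehydrates the free guanidino ketone to 16.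

Step 13. The weakly nucleophilic exocyclic amine must attack C4 of the silyl imidate cleanly while the phenol is only transiently silylated, and 17 is polar and oxidation-prone. The fallback sets out from 16 and comes back at 24. The benzyl ether 16, which has no free phenol, is condensed with 20 and N,O-bis(trimethylsilyl)acetamide under the step 13 conditions to give 4-({5-{[3-(benzyloxy)-4,5-dimethoxyphenyl]methyl}-4-[(4-methoxyphenyl)methyl]-1-methyl-1H-imidazol-2-yl}amino)-1-methyl-1H-imidazole-2,5-dione F4. The benzyl group of F4 is then removed with BCl3 and pentamethylbenzene (CH2Cl2, −78 °C), which avoids hydrogenating the acyl amidine and gives 24.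

**Further compounds**
F1 | step 8 | tert-butyl N-{1-[3-(benzyloxy)-4,5-dimethoxyphenyl]-3-oxopropan-2-yl}-N-methylcarbamate | CN(C(=O)OC(C)(C)C)C(C=O)Cc1cc(OCc2ccccc2)c(OC)c(OC)c1
F2 | step 8 | tert-butyl 5-[3-(benzyloxy)-4,5-dimethoxyphenyl]-4-[(tert-butoxycarbonyl)(methyl)amino]-3-hydroxy-2-(4-methoxyphenyl)pentanoate | COc1ccc(cc1)C(C(=O)OC(C)(C)C)C(O)C(Cc1cc(OCc2ccccc2)c(OC)c(OC)c1)N(C)C(=O)OC(C)(C)C
F3 | step 10 | 1-{1-[3-(benzyloxy)-4,5-dimethoxyphenyl]-4-(4-methoxyphenyl)-3-oxobutan-2-yl}-2,3-bis(tert-butoxycarbonyl)-1-methylguanidine | COc1ccc(CC(=O)C(Cc2cc(OCc3ccccc3)c(OC)c(OC)c2)N(C)C(=NC(=O)OC(C)(C)C)NC(=O)OC(C)(C)C)cc1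
F4 | step 13 | 4-({5-{[3-(benzyloxy)-4,5-dimethoxyphenyl]methyl}-4-[(4-methoxyphenyl)methyl]-1-methyl-1H-imidazol-2-yl}amino)-1-methyl-1H-imidazole-2,5-dione | COc1ccc(Cc2nc(NC3=NC(=O)N(C)C3=O)n(C)c2Cc2cc(OCc3ccccc3)c(OC)c(OC)c2)cc1
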